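The earlier runs and the new flask were computed with made-up constants; scatter was added.

Our closed vessel stirs starting material with a trace of enzyme and a trace of impurity under a held gas, and the question is how far one dose of enzyme carries the charge.

| flask | starting material | gas | enzyme | impurity | remark | time |
|---|---|---|---|---|---|---|
| north-east | 0.050 M | 3.8 mM (held) | 0.01 mol% | 5.3 µM | the very flask that is asked about, followed so far |  |
| north-west | 0.025 M | 3.8 mM (held) | 0.01 mol% | 5.3 µM | run made earlier |  |
| flask | 0.050 M | 3.8 mM (held) | 0.01 mol% | 5.3 µM |  | 5.0 d |

| run | time / h | product / % |
|---|---|---|
| north-east | 30.0 | 47.4 |
| north-east | 60.0 | 53.6 |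
| north-east | 96.0 | 54.9 |
| north-east | 120 | 54.6 |
| north-west | 1.33 | 4.9 |
| north-west | 3.00 | 8.9 |
| north-west | 8.00 | 16.6 |
| north-west | 20.0 | 25.3 |

(scatter of a reading: 0.5 percentage points)

- ochre: change nothing and wait 10 d more
- grey: at 5.0 d take out 90% of the product then present, then wait 10 d
- teal: at 5.0 d add enzyme, 100% of the amount charged, then wait 10 d
- violet: at 5.0 d add starting material, 50.0% of the amount charged, then wait 10 d

1. product, in percent of the starting material first charged, at 5.0 d
2. which option adds most product ("none" when 2 percentage points or less is all one gets) (ochre / grey / teal / violet / none)
3. product present, with what was taken out counted in, in percent of the starting material first charged, after ochre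
4. product present, with what was taken out counted in, in percent of the starting material first charged, after grey

- product taken out counts as made
- at the start none of the gas is in solution
- additions bring no volume worth counting

Were falling starting material the whole story, the first-order constant of the north-west run would hold, but it reads 0.0378 /h up to 1.33 h and 0.00918 /h from 8.00 h to 20.0 h, a quarter of that, so we take the enzyme to be dying. The north-east readings stand flat, so we commit to 54.8% now. That gives 27.4 mM as the yield of one dose of enzyme at this charge, the product it makes before the stall. With the rate stopped, we expect nothing from ochre, grey or violet. If a fresh equal dose yields as much again, it meets 22.6 mM of starting material, less than its yield, so starting material becomes the limiting reagent, the gain should be 45 percentage points, and we choose teal.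

The forecast gives 54.8% now, 55% after ochre, 55% after grey and teal as best, holding that “the flask has stalled with dead catalyst”.

The flask gives 54.7%, 54.7% after ochre, 54.7% after grey, and teal as best.

    starting material + enzyme ⇌ starting complex (K = 15.0 /M, k = 6.40 × 10⁵ /M/h)
    second substrate + starting complex ⇌ ternary complex (K = 3800 /M, k = 5.90 × 10⁶ /M/h)
    ternary complex → enzyme + product (k = 470 /h)
    enzyme + impurity → spent catalyst A (k = 1.20 × 10⁵ /M/h)
    product + ternary complex → spent catalyst B (k = 1.30 /M/h)
    gas ⇌ second substrate, rate k6*(csat - [second substrate]) (kL = 26.0 /h)

Impurity at 5.94 µM or enzyme at 0.0091 mol% moves the answer for now by 5 points. Teal gains 45 points, against the 45 points reckoned from the yield of a dose, and at 120 h the flask held 25% of its impurity.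

At fixed loading, enzyme concentration goes with the charge, so for the neighbour charged with 0.12 M of starting material, at the same impurity concentration, a yield in step with the enzyme is 65.7 mM, or 54.8% product. That neighbour gives 62.0%.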